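The route rests on cutting C15–C16 together with the lactone C19–O bond. C16, the γ-carbon of the 4-methylbutenolide ring (O–C16–C17–C18–C19), lies 1,3 to the oxygenated C14, so a C14 methyl ketone, reacting through C15, and a (Z)-4-oxo-2-enoate give both bonds and the C16 stereocentre in one boron aldol–lactonization. The precursor is the bis-triethylsilyl-protected decalin core (rings A and B) carrying a 3-methylene-4-oxopentyl chain on C9. It is made from (+)-larixol, which supplies C5, C6, C9 and C10; its 6α-oxygen directs oxidation of the equatorial C4 methyl to the ester. Reduction, peroxide displacement with inversion and desilylation finish.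

Key step: step 13

Remark (numbering): ring A is C1–C5/C10, ring B is C5–C10, the chain is C11–C19, C20 is the methyl on C17, C21 the exo-methylene on C13, C22 the methyl on C8, C23 the ester carbon and C24 the methyl on C4, C25 the methyl on C10.

Remark (starting material): commercial (+)-larixol already carries the 6α-oxygen, so only one remote oxidation (C23) is needed and it is directed by that oxygen.

Remark (assumption): (+)-Ipc2BCl, made from (−)-α-pinene, is taken to direct a methyl ketone enolate to the Si face of a (Z)-enal; should the sense prove opposite, its antipode is used with nothing else changed.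

Step 1
Reactants: 1 (+)-larixol
Product: 2 6α-hydroxy C13 methyl ketone with the C8=C22 exocyclic alkene
Conditions: KMnO4, acetone/H2O, 0 °C
Reagents that add atoms: none
Why: Permanganate oxidative cleavage of the tertiary vinyl carbinol (dihydroxylation, glycol cleavage, oxidative decarboxylation of the α-hydroxy acid) is the classical side-chain degradation of 13-hydroxylabd-14-enes and should leave the C13 methyl ketone, the hindered C8=C22 methylene and the 6α-hydroxyl reacting much more slowly; the C13 stereocentre is destroyed and none is formed.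

Step 2
Reactants: 2 6α-hydroxy C13 methyl ketone
Product: 3 8α,22-epoxy-6α-hydroxy C13 methyl ketone
Conditions: mCPBA, NaHCO3, CH2Cl2, 0 °C
Reagents that add atoms: 3-chloroperbenzoic acid OOC(=O)c1cccc(Cl)c1
Why: Prilezhaev epoxidation should occur on the α face of the exocyclic alkene (equatorial approach, away from the axial C25 methyl on C10), which sets C8 with its oxygen α, while the ketone and the hydroxyl are inert under bicarbonate buffering; any minor β-epoxide is removed by chromatography.

Step 3
Reactants: 3 8α,22-epoxy-6α-hydroxy C13 methyl ketone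
Product: 4 6α,23:8α,22-diepoxy C13 methyl ketone
Conditions: PhI(OAc)2, I2, cyclohexane, hν (tungsten lamp), rt
Reagents that add atoms: none
Why: In this Suárez hypoiodite reaction light homolyses the 6α-O–I bond, the alkoxy radical abstracts hydrogen from C23 through a six-membered transition state (the equatorial 4α-methyl is syn-pentane to the equatorial 6α-oxygen, whereas the axial C24 methyl and every other δ-hydrogen are out of reach), and iodination followed by intramolecular etherification closes the tetrahydrofuran, so that C4 becomes stereogenic with C23 α purely by geometry, the epoxide meanwhile masking the alkene from iodine.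

Step 4
Reactants: 4 6α,23:8α,22-diepoxy C13 methyl ketone
Product: 5 6α,23-epoxy-8α,13-diol (C13 epimers)
Conditions: LiAlH4, THF, 0 °C to rt
Reagents that add atoms: none
Why: Hydride opens the spiro-epoxide by SN2 attack at its unhindered CH2 terminus (C22), giving the 8α tertiary alcohol and the 8β-methyl without touching the C8–O bond, and also reduces the ketone to a C13 carbinol whose mixed configuration is erased in step 5, the cyclic ether being inert to LiAlH4.

Step 5
Reactants: 5 6α,23-epoxy-8α,13-diol
Product: 6 6α,23-epoxy-8α-hydroxy C13 methyl ketone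
Conditions: Dess–Martin periodinane, NaHCO3, CH2Cl2, rt
Reagents that add atoms: none
Why: Dess–Martin oxidation under bicarbonate buffering restores the C13 ketone from the only secondary alcohol and cannot touch the tertiary 8α-hydroxyl, acid being excluded because the δ-hydroxy ketone would cyclodehydrate to an enol ether; no stereocentre is affected.

Step 6
Reactants: 6 6α,23-epoxy-8α-hydroxy C13 methyl ketone
Product: 7 6α,23-epoxy-8α-triethylsilyloxy C13 methyl ketone
Conditions: TESOTf, 2,6-lutidine, CH2Cl2, −78 to 0 °C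
Reagents that add atoms: triethylsilyl trifluoromethanesulfonate CC[Si](CC)(CC)OS(=O)(=O)C(F)(F)F
Why: Silylation with a silyl triflate and a hindered pyridine base caps the tertiary 8α-hydroxyl at low temperature without enolising the ketone, and it is placed here because a free 8α-hydroxyl next to the C13 ketone would cyclise and be degraded under the oxidation of step 7.

Step 7
Reactants: 7 6α,23-epoxy-8α-triethylsilyloxy C13 methyl ketone
Product: 8 13-oxo-8α-triethylsilyloxy 23,6α-lactone
Conditions: RuCl3·xH2O (cat.), NaIO4, CCl4/MeCN/pH 7 phosphate buffer, rt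
Reagents that add atoms: sodium periodate [Na+].[O-]I(=O)(=O)=O (oxygen relayed by RuO4 formed in the flask)
Why: RuO4, regenerated catalytically by periodate, oxidises ethers at the α-methylene group, so C23H2 becomes the lactone carbonyl, whereas the other α-position (the axial C6–H flanked by the axial C24 and C25 methyls) is shielded, the ketone is inert and buffering preserves the tertiary silyl ether.

Step 8
Reactants: 8 13-oxo-8α-triethylsilyloxy 23,6α-lactone
Product: 10 methyl 6α-hydroxy-13-oxo-8α-triethylsilyloxy-23-oate, via potassium carboxylate 9 (not isolated)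
Conditions: KOH, MeOH/H2O, 60 °C; evaporate; MeI, DMF, rt
Reagents that add atoms: potassium hydroxide [K+].[OH-]; iodomethane CI
Why: Saponification opens the γ-lactone to the 6α-hydroxy carboxylate and SN2 O-methylation of this potassium salt gives the methyl ester without passing through the free hydroxy acid, which would relactonise; C4 and C6 keep their configuration because only the acyl C–O bond is broken.

Step 9
Reactants: 10 methyl 6α-hydroxy-13-oxo-8α-triethylsilyloxy-23-oate
Product: 11 methyl 13-oxo-6α,8α-bis(triethylsilyloxy)-23-oate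
Conditions: TESOTf, 2,6-lutidine, CH2Cl2, −78 °C
Reagents that add atoms: triethylsilyl trifluoromethanesulfonate CC[Si](CC)(CC)OS(=O)(=O)C(F)(F)F
Why: Silyl triflate silylation caps the hindered equatorial 6α-hydroxyl at once, which also removes the internal nucleophile that could re-form the lactone from the ester.

Step 10
Reactants: 11 methyl 13-oxo-6α,8α-bis(triethylsilyloxy)-23-oate
Product: 13 terminal enol triflate (C13(OTf)=C21H2), via lithium enolate 12 (not isolated)
Conditions: LiN(i-Pr)2, THF, −78 °C; PhNTf2, −78 to 0 °C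
Reagents that add atoms: N-phenylbis(trifluoromethanesulfonimide) O=S(=O)(N(c1ccccc1)S(=O)(=O)C(F)(F)F)C(F)(F)F
Why: Kinetic deprotonation by the bulky amide base at −78 °C occurs at the methyl group C21 and not at C12H2, and O-sulfonylation of the terminal enolate gives the 2-triflyloxy-1-alkene, the quaternary ester having no α-hydrogen and the silyl ethers being stable to the base.

Step 11
Reactants: 13 terminal enol triflate; 14 tributyl(1-ethoxyvinyl)stannane
Product: 16 bis-TES enone (C13=C21H2 and C14 methyl ketone), via ethoxy diene 15 (not isolated)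
Conditions: Pd(PPh3)4 (cat.), LiCl, THF, 65 °C; then aq. oxalic acid, THF, 0 °C
Reagents that add atoms: water O
Why: Stille coupling (oxidative addition of zerovalent palladium into the C13–OTf bond, chloride-assisted transmetalation from tin, reductive elimination) joins C13 to C14 as the 2-ethoxy diene, whose enol ether is hydrolysed by dilute oxalic acid to the C14 methyl ketone while the C13=C21 methylene and both silyl ethers persist; no stereocentre is involved.

Step 12
Reactants: 17 5-hydroxy-4-methylfuran-2(5H)-one
Product: 18 methyl (Z)-3-methyl-4-oxobut-2-enoate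
Conditions: MeI, K2CO3, DMF, 0 °C
Reagents that add atoms: iodomethane CI
Why: The pseudo-acid opens to its carboxylate under carbonate and SN2 O-methylation gives the open-chain formyl ester, whose Z geometry is inherited from the five-membered ring; the aldehyde is kept cold and used at once to prevent Z-to-E isomerisation.

Step 13
Reactants: 16 bis-TES enone; 18 methyl (Z)-3-methyl-4-oxobut-2-enoate
Product: 22 bis-TES C14 ketone bearing the complete (16S)-butenolide, via boron dienolate 19 (not isolated), via boron aldolate 20 (not isolated), via hydroxy enoate 21 (not isolated)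
Conditions: (+)-Ipc2BCl, Et3N, Et2O, 0 °C; 18, −78 to −20 °C; MeOH, pH 7 phosphate buffer; PPTS (cat.), CH2Cl2, rt in the work-up
Reagents that add atoms: none
Why: The chloroborane and Et3N enolise 16 at its methyl group C15, the only enolisable α-position because C13 is sp2, and the cross-conjugated enol borinate 19 adds to the formyl group of 18 through a closed six-membered boron transition state, forming C15–C16 as aldolate 20. This is the diisopinocampheylboron aldol of methyl ketones, followed by the familiar lactonisation of (Z)-4-hydroxy-2-enoates. After B–O cleavage in the buffered methanolic quench, the C16 hydroxyl of 21 attacks the cis-disposed methyl ester (5-exo-trig acyl substitution with loss of methanol) and closes the butenolide ring O–C16–C17–C18–C19. C16 (S) is set by the isopinocampheyl ligands, the (+)-reagent being chosen to send the enolate to the Si face of the (Z)-enal, and the remote core stereocentres are expected to have little say. The step needs 1,2-addition instead of conjugate or cycloaddition pathways (secured by the cyclic boron transition state and the more electrophilic formyl group), retention of the Z geometry of 18 (low temperature, no free base on the aldehyde), and no β-elimination of the acyloxy group from 22, which the non-basic, non-oxidative work-up secures.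

Step 14
Reactants: 22 bis-TES C14 ketone bearing the (16S)-butenolide
Product: 23 (14R)-allylic alcohol
Conditions: (S)-Me-CBS oxazaborolidine [(S)-1-methyl-3,3-diphenyltetrahydro-1H,3H-pyrrolo[1,2-c][1,3,2]oxazaborole], catecholborane, toluene, −78 °C
Reagents that add atoms: none
Why: In this Corey–Bakshi–Shibata reduction the ketone binds the oxazaborolidine boron anti to its larger α-branched alkenyl substituent (C13) and hydride is delivered from the nitrogen-bound borane to one face, which with the (S)-catalyst should give the (14R)-alcohol; 1,2-reduction is expected at −78 °C and the lactone and ester are inert to catecholborane.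

Step 15
Reactants: 23 (14R)-allylic alcohol
Product: 25 (14S)-hydroperoxide bis-TES ether, via mesylate 24 (not isolated)
Conditions: MsCl, Et3N, CH2Cl2, −40 °C; anhydrous H2O2 in Et2O (excess), −40 to 0 °C
Reagents that add atoms: hydrogen peroxide OO
Why: Sulfonylation turns the C14 oxygen into a leaving group without touching the C14–O bond, and SN2 displacement by hydrogen peroxide, a neutral α-effect nucleophile used in large excess in ether, should invert C14 to the (14S)-hydroperoxide, the absence of hydroxide sparing the butenolide and the low temperature disfavouring ionisation and SN2′ attack at C21.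

Step 16
Reactants: 25 (14S)-hydroperoxide bis-TES ether
Product: 26 CNP0324515.1 (target)
Conditions: HF·pyridine, pyridine, THF, 0 °C to rt
Reagents that add atoms: none
Why: Fluoride-driven cleavage of both triethylsilyl ethers with pyridine-buffered HF is mild enough for the allylic hydroperoxide, the butenolide and the 6α-hydroxy ester (no base, hence no Kornblum–DeLaMare fragmentation), and no stereocentre is touched.

Compound list
1 | (+)-larixol (labda-8(17),14-diene-6α,13S-diol) | C=C[C@@](C)(O)CC[C@@H]1[C@@]2(C)CCCC(C)(C)[C@@H]2[C@@H](O)CC1=C | starting material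
2 | 6α-hydroxy C13 methyl ketone with C8=C22 exocyclic alkene | CC(=O)CC[C@@H]1[C@@]2(C)CCCC(C)(C)[C@@H]2[C@@H](O)CC1=C | intermediate
3 | 8α,22-epoxy-6α-hydroxy C13 methyl ketone | CC(=O)CC[C@@H]1[C@@]2(C)CCCC(C)(C)[C@@H]2[C@@H](O)C[C@]13CO3 | intermediate
4 | 6α,23:8α,22-diepoxy C13 methyl ketone | CC(=O)CC[C@@H]1[C@@]2(C)CCC[C@@](C)(CO3)[C@@H]2[C@@H]3C[C@]14CO4 | intermediate
5 | 6α,23-epoxy-8α,13-diol (C13 epimers) | CC(O)CC[C@@H]1[C@@]2(C)CCC[C@@](C)(CO3)[C@@H]2[C@@H]3C[C@@]1(C)O | intermediate
6 | 6α,23-epoxy-8α-hydroxy C13 methyl ketone | CC(=O)CC[C@@H]1[C@@]2(C)CCC[C@@](C)(CO3)[C@@H]2[C@@H]3C[C@@]1(C)O | intermediate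
7 | 6α,23-epoxy-8α-triethylsilyloxy C13 methyl ketone | CC(=O)CC[C@@H]1[C@@]2(C)CCC[C@@](C)(CO3)[C@@H]2[C@@H]3C[C@@]1(C)O[Si](CC)(CC)CC | intermediate
8 | 13-oxo-8α-triethylsilyloxy 23,6α-lactone | CC(=O)CC[C@@H]1[C@@]2(C)CCC[C@@](C)(C(=O)O3)[C@@H]2[C@@H]3C[C@@]1(C)O[Si](CC)(CC)CC | intermediate
9 | potassium 6α-hydroxy-13-oxo-8α-triethylsilyloxy-23-oate (not isolated) | CC(=O)CC[C@@H]1[C@@]2(C)CCC[C@@](C)(C(=O)[O-])[C@@H]2[C@@H](O)C[C@@]1(C)O[Si](CC)(CC)CC.[K+] | intermediate
10 | methyl 6α-hydroxy-13-oxo-8α-triethylsilyloxy-23-oate | CC(=O)CC[C@@H]1[C@@]2(C)CCC[C@@](C)(C(=O)OC)[C@@H]2[C@@H](O)C[C@@]1(C)O[Si](CC)(CC)CC | intermediate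
11 | methyl 13-oxo-6α,8α-bis(triethylsilyloxy)-23-oate | CC(=O)CC[C@@H]1[C@@]2(C)CCC[C@@](C)(C(=O)OC)[C@@H]2[C@@H](O[Si](CC)(CC)CC)C[C@@]1(C)O[Si](CC)(CC)CC | intermediate
12 | lithium C13–C21 enolate of 11 (not isolated) | [Li+].[O-]C(=C)CC[C@@H]1[C@@]2(C)CCC[C@@](C)(C(=O)OC)[C@@H]2[C@@H](O[Si](CC)(CC)CC)C[C@@]1(C)O[Si](CC)(CC)CC | intermediate
13 | terminal enol triflate, C13(OTf)=C21H2 | C=C(OS(=O)(=O)C(F)(F)F)CC[C@@H]1[C@@]2(C)CCC[C@@](C)(C(=O)OC)[C@@H]2[C@@H](O[Si](CC)(CC)CC)C[C@@]1(C)O[Si](CC)(CC)CC | intermediate
14 | tributyl(1-ethoxyvinyl)stannane | CCOC(=C)[Sn](CCCC)(CCCC)CCCC | starting material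
15 | 2-ethoxy diene, C13(=C21H2)–C14(OEt)=C15H2 (not isolated) | CCOC(=C)C(=C)CC[C@@H]1[C@@]2(C)CCC[C@@](C)(C(=O)OC)[C@@H]2[C@@H](O[Si](CC)(CC)CC)C[C@@]1(C)O[Si](CC)(CC)CC | intermediate
16 | bis-TES enone: C13=C21H2, C14 methyl ketone (precursor of the key step) | CC(=O)C(=C)CC[C@@H]1[C@@]2(C)CCC[C@@](C)(C(=O)OC)[C@@H]2[C@@H](O[Si](CC)(CC)CC)C[C@@]1(C)O[Si](CC)(CC)CC | intermediate
17 | 5-hydroxy-4-methylfuran-2(5H)-one | CC1=CC(=O)OC1O | starting material
18 | methyl (Z)-3-methyl-4-oxobut-2-enoate | COC(=O)/C=C(C)\C=O | intermediate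
19 | (+)-diisopinocampheylboron dienolate of 16 (not isolated) | C=C(OB([C@H]1C[C@H]2C[C@@H]([C@@H]1C)C2(C)C)[C@H]1C[C@H]2C[C@@H]([C@@H]1C)C2(C)C)C(=C)CC[C@@H]1[C@@]2(C)CCC[C@@](C)(C(=O)OC)[C@@H]2[C@@H](O[Si](CC)(CC)CC)C[C@@]1(C)O[Si](CC)(CC)CC | intermediate
20 | (16S)-boron aldolate (not isolated) | O=C(C[C@H](OB([C@H]1C[C@H]2C[C@@H]([C@@H]1C)C2(C)C)[C@H]1C[C@H]2C[C@@H]([C@@H]1C)C2(C)C)/C(C)=C\C(=O)OC)C(=C)CC[C@@H]1[C@@]2(C)CCC[C@@](C)(C(=O)OC)[C@@H]2[C@@H](O[Si](CC)(CC)CC)C[C@@]1(C)O[Si](CC)(CC)CC | intermediate
21 | (16S)-16-hydroxy (Z)-enoate (not isolated) | O=C(C[C@H](O)/C(C)=C\C(=O)OC)C(=C)CC[C@@H]1[C@@]2(C)CCC[C@@](C)(C(=O)OC)[C@@H]2[C@@H](O[Si](CC)(CC)CC)C[C@@]1(C)O[Si](CC)(CC)CC | intermediate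
22 | bis-TES C14 ketone bearing the complete (16S)-butenolide | O=C(C[C@@H]1OC(=O)C=C1C)C(=C)CC[C@@H]1[C@@]2(C)CCC[C@@](C)(C(=O)OC)[C@@H]2[C@@H](O[Si](CC)(CC)CC)C[C@@]1(C)O[Si](CC)(CC)CC | intermediate
23 | (14R)-allylic alcohol, bis-TES | C=C(CC[C@@H]1[C@@]2(C)CCC[C@@](C)(C(=O)OC)[C@@H]2[C@@H](O[Si](CC)(CC)CC)C[C@@]1(C)O[Si](CC)(CC)CC)[C@@H](C[C@@H]1OC(=O)C=C1C)O | intermediate
24 | (14R)-mesylate, bis-TES (not isolated) | C=C(CC[C@@H]1[C@@]2(C)CCC[C@@](C)(C(=O)OC)[C@@H]2[C@@H](O[Si](CC)(CC)CC)C[C@@]1(C)O[Si](CC)(CC)CC)[C@@H](C[C@@H]1OC(=O)C=C1C)OS(C)(=O)=O | intermediate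
25 | (14S)-hydroperoxide, bis-TES | C=C(CC[C@@H]1[C@@]2(C)CCC[C@@](C)(C(=O)OC)[C@@H]2[C@@H](O[Si](CC)(CC)CC)C[C@@]1(C)O[Si](CC)(CC)CC)[C@H](C[C@@H]1OC(=O)C=C1C)OO | intermediate
26 | CNP0324515.1 | C=C(CC[C@@H]1[C@@]2(C)CCC[C@@](C)(C(=O)OC)[C@@H]2[C@@H](O)C[C@@]1(C)O)[C@H](C[C@@H]1OC(=O)C=C1C)OO | target

Total step count: 16. Longest linear sequence: 15 steps (steps 1–11 and 13–16, from larixol).

Steps most likely to fail

Step 15. The allylic mesylate may ionise, or be attacked at the terminal methylene C21 (SN2′). Either would erode the C14 configuration or transpose the peroxide, and neutral H2O2 may also substitute too slowly. The fallback sets out from alcohol 23 and keeps the sulfonate activation, but uses a masked, anionic peroxide nucleophile. The mesylate is treated with 2-methoxyprop-2-yl hydroperoxide and CsOH·H2O in DMF at 0 °C, which should give the peroxyketal F7 by SN2 inversion. Mild hydrolysis (AcOH/THF/H2O, rt) then releases the hydroperoxide, and the route is rejoined at 25.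

Step 13. Enolisation may be incomplete, facial selectivity at C16 may be poor, or the β-acyloxy ketone may eliminate during the reaction. The fallback sets out from enone 16 and replaces the boron enolate by a silicon-based Mukaiyama aldol. TMSOTf and Et3N (CH2Cl2, −78 °C) give the trimethylsilyl dienol ether F6. A Lewis-base-catalysed aldol with 18 (SiCl4, chiral binaphthyl-derived bisphosphoramide, i-Pr2NEt, CH2Cl2, −78 °C) then forms C15–C16 through an open transition state under catalyst control. Buffered work-up passes through hydroxy enoate 21, which lactonises with PPTS, and the route is rejoined at 22.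

Step 3. The iodine-based conditions may open the epoxide or iodinate the ketone α-position, or the alkoxy radical may fragment instead of abstracting hydrogen. The fallback sets out from epoxy alcohol 3 and uses Barton nitrite photolysis, which reaches C23 by the same 1,5-hydrogen shift without iodine.
- O-nitrosation (NOCl, pyridine, −20 °C) gives the 6α-nitrite ester F1.
- Irradiation (Hg lamp, Pyrex, benzene, rt) transfers NO to C23, and the nitroso compound tautomerises to the C23 oxime F2.
- Aqueous TiCl3/NH4OAc cleaves the oxime to the aldehyde, which closes onto the 6α-hydroxyl as the lactol F3.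
- LiAlH4 reduces lactol, epoxide and ketone to the 6α,8α,13,23-tetraol F4.
- TEMPO/PhI(OAc)2 oxidises the primary C23 alcohol through the lactol to the lactone, and the C13 carbinol to the ketone, giving the 8α-hydroxy keto lactone F5.
- TESOTf/2,6-lutidine silylates the tertiary hydroxyl, and the route is rejoined at lactone 8.

Further compounds
F1 | step 3 | 6α-nitrite ester of 3 | CC(=O)CC[C@@H]1[C@@]2(C)CCCC(C)(C)[C@@H]2[C@@H](ON=O)C[C@]13CO3
F2 | step 3 | 8α,22-epoxy-6α-hydroxy-13-oxo C23 oxime | CC(=O)CC[C@@H]1[C@@]2(C)CCC[C@@](C)(C=NO)[C@@H]2[C@@H](O)C[C@]13CO3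
F3 | step 3 | 8α,22-epoxy-13-oxo 6α,23-lactol (anomers) | CC(=O)CC[C@@H]1[C@@]2(C)CCC[C@@](C)(C(O)O3)[C@@H]2[C@@H]3C[C@]14CO4
F4 | step 3 | 6α,8α,13,23-tetraol (C13 epimers) | CC(O)CC[C@@H]1[C@@]2(C)CCC[C@@](C)(CO)[C@@H]2[C@@H](O)C[C@@]1(C)O
F5 | step 3 | 8α-hydroxy-13-oxo 23,6α-lactone | CC(=O)CC[C@@H]1[C@@]2(C)CCC[C@@](C)(C(=O)O3)[C@@H]2[C@@H]3C[C@@]1(C)O
F6 | step 13 | trimethylsilyl dienol ether of 16 | C=C(O[Si](C)(C)C)C(=C)CC[C@@H]1[C@@]2(C)CCC[C@@](C)(C(=O)OC)[C@@H]2[C@@H](O[Si](CC)(CC)CC)C[C@@]1(C)O[Si](CC)(CC)CC
F7 | step 15 | (14S)-2-methoxyprop-2-yl peroxide (peroxyketal), bis-TES | C=C(CC[C@@H]1[C@@]2(C)CCC[C@@](C)(C(=O)OC)[C@@H]2[C@@H](O[Si](CC)(CC)CC)C[C@@]1(C)O[Si](CC)(CC)CC)[C@H](C[C@@H]1OC(=O)C=C1C)OOC(C)(C)OC
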